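**Strategy.** The flavone is disconnected across ring C at C4–C4a and O1–C2, leading back to a pentaoxygenated resorcinol and an α-methoxy β-keto ester. Ring A bears oxygen on every carbon except C4a. In the phenol this is the only C–H, ortho to the hydroxyl that becomes O1 on C8a and para to the hydroxyl that remains as the C7 hydroxyl. One thermal Mentzer condensation should therefore form both bonds, close the pyranone, bring in the 3-methoxy group and deliver the target without any protecting group. Its precursors are 2,4,5-trimethoxybenzene-1,3-diol and racemic ethyl 2-methoxy-3-(4-methoxyphenyl)-3-oxopropanoate.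

Key step: step 6

Remark 1: the target has no stereocentre; the keto ester is used as the racemate and its stereocentre vanishes when C3 becomes trigonal.
Remark 2: the keto ester is kept in the ethyl series (ethyl methoxyacetate as building block), because assembly from methyl esters would give the methyl, not the ethyl, keto ester.
Remark 3: the diol is reached by a regiodefined hydroxylation of a 2,4,5-trimethoxyphenol derivative, so that no statistical O-methylation of a symmetric resorcinol is needed. Locants of benzene intermediates follow each compound name; in diol 8 the single C–H carbon is C6.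

**Step 1**
Reactants: 1 2,4,5-trimethoxybenzaldehyde
Product: 3 2,4,5-trimethoxyphenol, via 2,4,5-trimethoxyphenyl formate 2 (not isolated)
Conditions: 30% aq. H2O2, H2SO4 (cat.), MeOH, rt
Reagents that add atoms: hydrogen peroxide, OO
Why: Dakin oxidation under acid catalysis (Baeyer–Villiger-type migration of the electron-rich aryl group in the peroxyhemiacetal) should give formate 2, which is methanolysed in the same flask to the phenol.

**Step 2**
Reactants: 3 2,4,5-trimethoxyphenol
Product: 4 triisopropyl(2,4,5-trimethoxyphenoxy)silane
Conditions: iPr3SiCl, imidazole, DMF, rt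
Reagents that add atoms: triisopropylsilyl chloride, CC(C)[Si](Cl)(C(C)C)C(C)C
Why: Imidazole-promoted O-silylation of a phenol should proceed cleanly, and the bulky silyl ether tolerates alkyllithium bases, binds lithium poorly and screens the neighbouring C6–H.

**Step 3**
Reactants: 4 triisopropyl(2,4,5-trimethoxyphenoxy)silane
Product: 7 2,3,6-trimethoxy-5-(triisopropylsilyloxy)phenol, via aryllithium 5 (not isolated), via dimethyl arylboronate 6 (not isolated)
Conditions: n-BuLi, TMEDA, THF, 0 °C; B(OMe)3, −78 °C to rt; then 30% aq. H2O2, AcOH, 0 °C to rt; aq. Na2SO3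
Reagents that add atoms: hydrogen peroxide, OO
Why: Directed ortho-metalation followed by borylation and oxidation should hydroxylate C3, because C3–H lies between two methoxy groups that chelate lithium together whereas C6–H is flanked by the non-coordinating, bulky silyloxy group, and peroxide then converts the C–B bond into C–O at the same carbon by 1,2-aryl shift.

**Step 4**
Reactants: 7 2,3,6-trimethoxy-5-(triisopropylsilyloxy)phenol
Product: 8 2,4,5-trimethoxybenzene-1,3-diol
Conditions: Bu4NF, AcOH, THF, 0 °C, Ar
Reagents that add atoms: none
Why: Fluoride-induced cleavage of the aryl silyl ether, driven by Si–F bond formation, should free the second hydroxyl, and the acetic acid buffer keeps the electron-rich resorcinol protonated and less prone to air oxidation.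

**Step 5**
Reactants: 9 ethyl methoxyacetate; 10 4-methoxybenzoyl chloride
Product: 12 racemic ethyl 2-methoxy-3-(4-methoxyphenyl)-3-oxopropanoate, via lithium enolate 11 (not isolated)
Conditions: LiN(SiMe3)2 (2.1 equiv), 9 (2.1 equiv), THF, −78 °C; then 10 (1.0 equiv), −78 to 0 °C; aq. NH4Cl
Reagents that add atoms: none
Why: Crossed Claisen-type C-acylation of a lithium ester enolate by an acid chloride should give the keto ester, since the second equivalent of enolate deprotonates the more acidic product and so suppresses double acylation; the new stereocentre forms without control because the racemate is wanted.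

**Step 6**
Reactants: 8 2,4,5-trimethoxybenzene-1,3-diol; 12 racemic ethyl 2-methoxy-3-(4-methoxyphenyl)-3-oxopropanoate
Product: 15 7-hydroxy-3,5,6,8-tetramethoxy-2-(4-methoxyphenyl)-4H-chromen-4-one (the target), via aroyl(methoxy)ketene 13 (not isolated), via hydroxyaryl diketone 14 (not isolated)
Conditions: Ph2O, 240–250 °C, Ar, 12 (1.5 equiv), EtOH distilled off; chromatography
Reagents that add atoms: none
Why: On heating, keto ester 12 should expel ethanol to give ketene 13, which acylates diol 8 at its only ring C–H (C6, the future C4a), directly or by O-acylation and thermal acyl shift, to give diketone 14 and thus the C4–C4a bond. The C1 hydroxyl (future O1 on C8a) then adds to the aroyl carbonyl in a 6-exo-trig closure, and loss of water from the hemiketal forms O1–C2 and the C2=C3 double bond of ring C. The closest known reaction type is the Mentzer pyrocondensation (Simonis-type chromone annulation) of activated phenols such as phloroglucinol with α-substituted β-keto esters. No stereocentre is created, and the stereocentre of racemic 12 is erased when C3 becomes trigonal. Site selectivity rests on the substrate: C6 is the sole unsubstituted ring carbon and is activated by an ortho and a para hydroxyl, and only the C1 hydroxyl is ortho to the new acyl group, so the C3 hydroxyl cannot cyclise and emerges as the free C7 hydroxyl. Chromone rather than coumarin formation follows from the acid-free thermal ketene pathway, in which the ester carbon and not the ketone carbon bonds to the ring.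

**Compound list**
1 | 2,4,5-trimethoxybenzaldehyde | O=Cc1cc(OC)c(OC)cc1OC | starting material
2 | 2,4,5-trimethoxyphenyl formate | O=COc1cc(OC)c(OC)cc1OC | intermediate
3 | 2,4,5-trimethoxyphenol | Oc1cc(OC)c(OC)cc1OC | intermediate
4 | triisopropyl(2,4,5-trimethoxyphenoxy)silane | CC(C)[Si](Oc1cc(OC)c(OC)cc1OC)(C(C)C)C(C)C | intermediate
5 | [2,3,6-trimethoxy-5-(triisopropylsilyloxy)phenyl]lithium | CC(C)[Si](Oc1cc(OC)c(OC)c([Li])c1OC)(C(C)C)C(C)C | intermediate
6 | dimethyl [2,3,6-trimethoxy-5-(triisopropylsilyloxy)phenyl]boronate | COB(OC)c1c(OC)c(OC)cc(O[Si](C(C)C)(C(C)C)C(C)C)c1OC | intermediate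
7 | 2,3,6-trimethoxy-5-(triisopropylsilyloxy)phenol | Oc1c(OC)c(OC)cc(O[Si](C(C)C)(C(C)C)C(C)C)c1OC | intermediate
8 | 2,4,5-trimethoxybenzene-1,3-diol | Oc1cc(OC)c(OC)c(O)c1OC | intermediate
9 | ethyl methoxyacetate | CCOC(=O)COC | starting material
10 | 4-methoxybenzoyl chloride | COc1ccc(cc1)C(Cl)=O | starting material
11 | lithium 1-ethoxy-2-methoxyethen-1-olate (chelated enolate, OLi cis to OMe) | [Li]O/C(OCC)=C\OC | intermediate
12 | racemic ethyl 2-methoxy-3-(4-methoxyphenyl)-3-oxopropanoate | CCOC(=O)C(OC)C(=O)c1ccc(OC)cc1 | intermediate
13 | 2-methoxy-3-(4-methoxyphenyl)-3-oxoprop-1-en-1-one (aroyl(methoxy)ketene) | COC(=C=O)C(=O)c1ccc(OC)cc1 | intermediate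
14 | racemic 1-(2,4-dihydroxy-3,5,6-trimethoxyphenyl)-2-methoxy-3-(4-methoxyphenyl)propane-1,3-dione | COc1ccc(cc1)C(=O)C(OC)C(=O)c1c(O)c(OC)c(O)c(OC)c1OC | intermediate
15 | 7-hydroxy-3,5,6,8-tetramethoxy-2-(4-methoxyphenyl)-4H-chromen-4-one | COc1ccc(-c2oc3c(OC)c(O)c(OC)c(OC)c3c(=O)c2OC)cc1 | target

**Step count**
Total step count: 6. Longest linear sequence: 5 steps (steps 1, 2, 3, 4 and 6); step 5 is the convergent branch.

**Steps most likely to fail**

1. Step 6 (key condensation). At 240 °C the electron-rich diol may be oxidised or degraded before C-acylation, the reaction may stall at an O-acyl ester, or the keto ester may be consumed by ketene self-reaction. The fallback builds ring C stepwise by known chemistry and sets out from diol 8. Hoesch acylation with methoxyacetonitrile (ZnCl2, HCl gas, Et2O, 0 °C; then hot water) at the same lone C–H should give 1-(2,4-dihydroxy-3,5,6-trimethoxyphenyl)-2-methoxyethan-1-one F1. Allan–Robinson condensation of this ketone with 4-methoxybenzoic anhydride and potassium 4-methoxybenzoate at about 180 °C should give the flavone as its 7-O-aroyl ester, 3,5,6,8-tetramethoxy-2-(4-methoxyphenyl)-4-oxo-4H-chromen-7-yl 4-methoxybenzoate F2. Saponification (KOH, aq. EtOH, reflux; then acid) rejoins the route at target 15.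

2. Step 3 (metalation and hydroxylation). Metalation may occur at the wrong ring C–H (C6) or remain incomplete, and the new phenol may be over-oxidised by peroxide. The fallback replaces deprotonation by electronically controlled electrophilic substitution and sets out from phenol 3. Acylation (pivaloyl chloride, Et3N, DMAP cat., CH2Cl2) should give 2,4,5-trimethoxyphenyl pivalate F3. Bromination (NBS, MeCN, 0 °C) should go to C3, which is flanked by two methoxy groups, and not to C6, which sits beside the deactivating acyloxy group, giving 3-bromo-2,4,5-trimethoxyphenyl pivalate F4. Hydroxylation of the aryl bromide (Pd2(dba)3, tBuXPhos, KOH, dioxane/H2O, 100 °C; then acid), during which the pivalate is saponified, rejoins the route at diol 8 and makes steps 2 to 4 unnecessary.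

3. Step 5 (enolate acylation). O-acylation or double acylation of the enolate and self-condensation of the ester may erode the C-acylation. The fallback separates C–C bond formation from the oxidation level and sets out from ethyl methoxyacetate 9. Aldol addition of its lithium enolate (LiN(iPr)2, THF, −78 °C) to 4-methoxybenzaldehyde should give ethyl 3-hydroxy-2-methoxy-3-(4-methoxyphenyl)propanoate F5 as a mixture of racemic diastereomers. Oxidation of the benzylic alcohol (Dess–Martin periodinane, CH2Cl2, rt) converges both diastereomers and rejoins the route at keto ester 12.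

**Further compounds**
F1 | step 6 | 1-(2,4-dihydroxy-3,5,6-trimethoxyphenyl)-2-methoxyethan-1-one | COCC(=O)c1c(O)c(OC)c(O)c(OC)c1OC
F2 | step 6 | 3,5,6,8-tetramethoxy-2-(4-methoxyphenyl)-4-oxo-4H-chromen-7-yl 4-methoxybenzoate | COc1ccc(-c2oc3c(OC)c(OC(=O)c4ccc(OC)cc4)c(OC)c(OC)c3c(=O)c2OC)cc1
F3 | step 3 | 2,4,5-trimethoxyphenyl pivalate | CC(C)(C)C(=O)Oc1cc(OC)c(OC)cc1OC
F4 | step 3 | 3-bromo-2,4,5-trimethoxyphenyl pivalate | CC(C)(C)C(=O)Oc1cc(OC)c(OC)c(Br)c1OC
F5 | step 5 | ethyl 3-hydroxy-2-methoxy-3-(4-methoxyphenyl)propanoate (mixture of racemic diastereomers) | CCOC(=O)C(OC)C(O)c1ccc(OC)cc1
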